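**Retrosynthetic overview**
1. The 4-hydroxy-enone comes from a bicyclic endoperoxide made by [4+2] cycloaddition of singlet oxygen to a 2-silyloxycyclohexa-1,3-diene; this fixes C1=O/C4–O and sets C4 anti to the C5/C6 oxygens.
2. The silyloxydiene comes from a 6-alkyl-6-hydroxy-5-silyloxycyclohex-2-enone, closed by ring-closing metathesis of an α'-hydroxy vinyl ketone bearing an allyl group.
3. That dienone comes from Felkin–Anh addition of 1-lithio-1-methoxyallene (acryloyl anion equivalent) to an α-silyloxy ketone (C6 set from C5), itself from a Weinreb amide and a C21 Grignard reagent.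
4. The Weinreb amide comes from methyl (R)-glycidate (C5 is bought) and a vinyl Grignard reagent; the C21 chloride from oleyl bromide and 1-bromo-3-chloropropane.
5. Ring order: carbocycle first (metathesis), then the 2,3-dioxabicyclo[2.2.2]octene peroxide ring (cycloaddition), which is opened again in the same flask.

Assumption: geometrically pure oleyl bromide and methyl (R)-glycidate (serine-derived) are purchased; ring positions are numbered as in the target (C1 = C=O, C6 = carbinol carbon bearing the chain).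

**Step 1**
Reactants: 1 (9Z)-1-bromooctadec-9-ene (oleyl bromide)
Product: 3 (12Z)-1-chlorohenicos-12-ene, via oleylmagnesium bromide 2 (not isolated)
Conditions: Mg, THF, 40 °C; then Br(CH2)3Cl (1.5 equiv), Li2CuCl4 (3 mol%), THF, −10 °C → rt
Reagents that add atoms: 1-bromo-3-chloropropane (ClCCCBr)
Why: Copper-catalysed sp3–sp3 Grignard cross-coupling (Kochi coupling) in which the C–Br end of the dihalide reacts much faster than the C–Cl end, adding three carbons without touching the Z-alkene; no stereocentre is formed.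

**Step 2**
Reactants: 4 methyl (2R)-oxirane-2-carboxylate (methyl (R)-glycidate)
Product: 5 methyl (2R)-2-hydroxypent-4-enoate
Conditions: CH2=CHMgBr (1.3 equiv), CuBr·SMe2 (10 mol%), THF, −60 → −30 °C; NH4Cl (aq)
Reagents that add atoms: vinylmagnesium bromide (C=C[Mg]Br)
Why: Copper-catalysed SN2 epoxide opening at the unsubstituted C3; the C2–O bond is untouched, so the bought (R) centre (future C5) is retained.

**Step 3**
Reactants: 5 methyl (2R)-2-hydroxypent-4-enoate
Product: 6 methyl (2R)-2-[(tert-butyldimethylsilyl)oxy]pent-4-enoate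
Conditions: TBSCl, imidazole, DMF, rt
Reagents that add atoms: tert-butyldimethylsilyl chloride (CC(C)(C)[Si](C)(C)Cl)
Why: Silyl ether formation that installs a bulky, non-chelating group on the C5 oxygen, needed for Felkin–Anh control in step 6; the stereocentre is not touched.

**Step 4**
Reactants: 6 methyl (2R)-2-[(tert-butyldimethylsilyl)oxy]pent-4-enoate
Product: 7 (2R)-2-[(tert-butyldimethylsilyl)oxy]-N-methoxy-N-methylpent-4-enamide
Conditions: MeNH(OMe)·HCl, i-PrMgCl, THF, −20 → 0 °C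
Reagents that add atoms: N,O-dimethylhydroxylamine hydrochloride (CNOC.Cl)
Why: Weinreb amidation of the ester by the magnesium amide at low temperature, conditions that do not enolise the α-silyloxy centre.

**Step 5**
Reactants: 7 (2R)-2-[(tert-butyldimethylsilyl)oxy]-N-methoxy-N-methylpent-4-enamide; 3 (12Z)-1-chlorohenicos-12-ene
Product: 9 (4R,17Z)-4-[(tert-butyldimethylsilyl)oxy]hexacosa-1,17-dien-5-one, via henicosenylmagnesium chloride 8 (not isolated)
Conditions: 3, Mg, I2 (cat.), THF, 65 °C; then 7, THF, 0 °C; NH4Cl (aq)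
Reagents that add atoms: none
Why: Weinreb ketone synthesis, where the chelated tetrahedral intermediate stops the Grignard addition at the ketone; the ketone carbon becomes C6 and the C5 centre is unchanged.

**Step 6**
Reactants: 9 (4R,17Z)-4-[(tert-butyldimethylsilyl)oxy]hexacosa-1,17-dien-5-one
Product: 11 (4R,5R)-5-[(tert-butyldimethylsilyl)oxy]-4-[(12Z)-henicos-12-en-1-yl]-4-hydroxyocta-1,7-dien-3-one, via lithium allenyl carbinolate 10 (not isolated)
Conditions: methoxyallene, n-BuLi, THF, −40 °C; then 9, −78 °C; then 1 M HCl, THF, 0 °C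
Reagents that add atoms: methoxyallene (COC=C=C); water (O)
Why: 1,2-Addition of 1-lithio-1-methoxyallene under Felkin–Anh control (non-chelating C–OTBS bond anti to the nucleophile, allyl group inside) places the new C6 hydroxyl syn to the C5 oxygen (6R in the target), and mild acid hydrolyses the allenyl enol ether to the vinyl ketone.

**Step 7**
Reactants: 11 (4R,5R)-5-[(tert-butyldimethylsilyl)oxy]-4-[(12Z)-henicos-12-en-1-yl]-4-hydroxyocta-1,7-dien-3-one
Product: 12 (5R,6R)-5-[(tert-butyldimethylsilyl)oxy]-6-[(12Z)-henicos-12-en-1-yl]-6-hydroxycyclohex-2-en-1-one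
Conditions: second-generation Grubbs catalyst RuCl2(=CHPh)(PCy3)(H2IMes) (5 mol%), CH2Cl2 (5 mM), 40 °C, N2 sparge
Reagents that add atoms: none
Why: Ring-closing metathesis of the two terminal alkenes gives the six-membered enone with loss of ethylene, the intramolecular closure at high dilution outpacing any reaction of the internal Z-alkene; no stereocentre changes.

**Step 8**
Reactants: 12 (5R,6R)-5-[(tert-butyldimethylsilyl)oxy]-6-[(12Z)-henicos-12-en-1-yl]-6-hydroxycyclohex-2-en-1-one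
Product: 13 (5R,6R)-5-[(tert-butyldimethylsilyl)oxy]-6-[(12Z)-henicos-12-en-1-yl]-1,6-bis[(trimethylsilyl)oxy]cyclohexa-1,3-diene
Conditions: TMSOTf (2.5 equiv), Et3N (4 equiv), CH2Cl2, 0 °C; pentane extraction, used crude
Reagents that add atoms: trimethylsilyl trifluoromethanesulfonate (C[Si](C)(C)OS(=O)(=O)C(F)(F)F)
Why: Soft enolisation (silyl dienol ether formation): O-silylation of the enone and loss of the γ-proton at C4, the only enolisable position because C6 is quaternary, gives the 2-silyloxy-1,3-diene while the tertiary hydroxyl is capped as its TMS ether.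

**Step 9**
Reactants: 13 (5R,6R)-5-[(tert-butyldimethylsilyl)oxy]-6-[(12Z)-henicos-12-en-1-yl]-1,6-bis[(trimethylsilyl)oxy]cyclohexa-1,3-diene
Product: 17 (4S,5R,6R)-6-[(12Z)-henicos-12-en-1-yl]-4,5,6-trihydroxycyclohex-2-en-1-one, via endoperoxide 14 (not isolated), via silylperoxy enone 15 (not isolated), via silylated hydroxy enone 16 (not isolated)
Conditions: O2, hν (visible), tetraphenylporphyrin (cat.), CH2Cl2, −78 °C; then PPh3, −78 → 0 °C; then HF·pyridine, THF, 0 °C → rt
Reagents that add atoms: dioxygen (O=O)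
Why: Singlet oxygen adds in a [4+2] cycloaddition across C1/C4 of the silyloxydiene from the face anti to the C5 and C6 silyloxy groups, setting C4 as S; the bridgehead peroxy ketal collapses by silyl shift to the 4-silylperoxy enone, PPh3 reduces the O–O bond and HF·pyridine removes the three silyl ethers.

**Compound list**
1 | (9Z)-1-bromooctadec-9-ene (oleyl bromide) | CCCCCCCC/C=C\CCCCCCCCBr | starting material
2 | [(9Z)-octadec-9-en-1-yl]magnesium bromide | CCCCCCCC/C=C\CCCCCCCC[Mg]Br | intermediate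
3 | (12Z)-1-chlorohenicos-12-ene | CCCCCCCC/C=C\CCCCCCCCCCCCl | intermediate
4 | methyl (2R)-oxirane-2-carboxylate | COC(=O)[C@H]1CO1 | starting material
5 | methyl (2R)-2-hydroxypent-4-enoate | COC(=O)[C@H](O)CC=C | intermediate
6 | methyl (2R)-2-[(tert-butyldimethylsilyl)oxy]pent-4-enoate | COC(=O)[C@H](O[Si](C)(C)C(C)(C)C)CC=C | intermediate
7 | (2R)-2-[(tert-butyldimethylsilyl)oxy]-N-methoxy-N-methylpent-4-enamide | CON(C)C(=O)[C@H](O[Si](C)(C)C(C)(C)C)CC=C | intermediate
8 | [(12Z)-henicos-12-en-1-yl]magnesium chloride | CCCCCCCC/C=C\CCCCCCCCCCC[Mg]Cl | intermediate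
9 | (4R,17Z)-4-[(tert-butyldimethylsilyl)oxy]hexacosa-1,17-dien-5-one | CCCCCCCC/C=C\CCCCCCCCCCCC(=O)[C@H](O[Si](C)(C)C(C)(C)C)CC=C | intermediate
10 | lithium (4R,5R)-5-[(tert-butyldimethylsilyl)oxy]-4-[(12Z)-henicos-12-en-1-yl]-3-methoxyocta-1,2,7-trien-4-olate | CCCCCCCC/C=C\CCCCCCCCCCC[C@]([C@H](O[Si](C)(C)C(C)(C)C)CC=C)(O[Li])C(OC)=C=C | intermediate
11 | (4R,5R)-5-[(tert-butyldimethylsilyl)oxy]-4-[(12Z)-henicos-12-en-1-yl]-4-hydroxyocta-1,7-dien-3-one | CCCCCCCC/C=C\CCCCCCCCCCC[C@]([C@H](O[Si](C)(C)C(C)(C)C)CC=C)(O)C(=O)C=C | intermediate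
12 | (5R,6R)-5-[(tert-butyldimethylsilyl)oxy]-6-[(12Z)-henicos-12-en-1-yl]-6-hydroxycyclohex-2-en-1-one | CCCCCCCC/C=C\CCCCCCCCCCC[C@]1(O)C(=O)C=CC[C@H]1O[Si](C)(C)C(C)(C)C | intermediate
13 | (5R,6R)-5-[(tert-butyldimethylsilyl)oxy]-6-[(12Z)-henicos-12-en-1-yl]-1,6-bis[(trimethylsilyl)oxy]cyclohexa-1,3-diene | CCCCCCCC/C=C\CCCCCCCCCCC[C@]1(O[Si](C)(C)C)C(O[Si](C)(C)C)=CC=C[C@H]1O[Si](C)(C)C(C)(C)C | intermediate
14 | (1S,4S,7R,8R)-8-[(tert-butyldimethylsilyl)oxy]-7-[(12Z)-henicos-12-en-1-yl]-1,7-bis[(trimethylsilyl)oxy]-2,3-dioxabicyclo[2.2.2]oct-5-ene (peroxide bridge anti to the silyloxy groups) | CCCCCCCC/C=C\CCCCCCCCCCC[C@]1(O[Si](C)(C)C)[C@@]2(O[Si](C)(C)C)C=C[C@H](OO2)[C@H]1O[Si](C)(C)C(C)(C)C | intermediate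
15 | (4S,5R,6R)-5-[(tert-butyldimethylsilyl)oxy]-6-[(12Z)-henicos-12-en-1-yl]-6-[(trimethylsilyl)oxy]-4-[(trimethylsilyl)peroxy]cyclohex-2-en-1-one | CCCCCCCC/C=C\CCCCCCCCCCC[C@]1(O[Si](C)(C)C)C(=O)C=C[C@H](OO[Si](C)(C)C)[C@H]1O[Si](C)(C)C(C)(C)C | intermediate
16 | (4S,5R,6R)-5-[(tert-butyldimethylsilyl)oxy]-6-[(12Z)-henicos-12-en-1-yl]-4,6-bis[(trimethylsilyl)oxy]cyclohex-2-en-1-one | CCCCCCCC/C=C\CCCCCCCCCCC[C@]1(O[Si](C)(C)C)C(=O)C=C[C@H](O[Si](C)(C)C)[C@H]1O[Si](C)(C)C(C)(C)C | intermediate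
17 | (4S,5R,6R)-6-[(12Z)-henicos-12-en-1-yl]-4,5,6-trihydroxycyclohex-2-en-1-one | CCCCCCCC/C=C\CCCCCCCCCCC[C@]1(O)C(=O)C=C[C@H](O)[C@H]1O | target

**Step count**
Total: 9 steps. Longest linear sequence: 8 steps (4 → 17, steps 2–9); the chain branch (step 1) joins in step 5.

**Three steps most likely to fail**

Step 6 (Felkin–Anh addition to an acyclic, enolisable α-silyloxy ketone). The diastereomer ratio may be modest, and the chelation-type isomer would give the trans-diol. The fallback sets out from 7 and comes back at 12, setting C6 by 1,2-induction in a ring instead. Amide 7 reacts with allylMgBr to give (5R)-5-[(tert-butyldimethylsilyl)oxy]octa-1,7-dien-4-one F1. Ring-closing metathesis with the second-generation Grubbs catalyst RuCl2(=CHPh)(PCy3)(H2IMes), before any chain alkene is present, gives (6R)-6-[(tert-butyldimethylsilyl)oxy]cyclohex-3-en-1-one F2. Brief treatment with catalytic DBU at 0 °C moves the alkene into conjugation, giving (6R)-6-[(tert-butyldimethylsilyl)oxy]cyclohex-2-en-1-one F3; this step can erode the α-silyloxy centre and must be kept short. The organocerium reagent from 8 and CeCl3 adds 1,2 to F3 anti to the neighbouring silyl ether, giving (1S,6R)-6-[(tert-butyldimethylsilyl)oxy]-1-[(12Z)-henicos-12-en-1-yl]cyclohex-2-en-1-ol F4. VO(acac)2 with t-BuOOH epoxidises only the allylic alkene, syn to the tertiary hydroxyl, giving (1S,2S,3R,6S)-3-[(tert-butyldimethylsilyl)oxy]-2-[(12Z)-henicos-12-en-1-yl]-7-oxabicyclo[4.1.0]heptan-2-ol F5. LiNEt2 isomerises the epoxide, the only β-hydrogens being on the CH2 side, to (1S,2S,6R)-6-[(tert-butyldimethylsilyl)oxy]-1-[(12Z)-henicos-12-en-1-yl]cyclohex-3-ene-1,2-diol F6. Dess–Martin oxidation of its secondary allylic alcohol gives 12.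

Step 7 (metathesis of an electron-poor vinyl ketone in a molecule with an internal Z-alkene). The active Ru carbene may isomerise or cleave the chain alkene, or the closure may stall. The fallback sets out from 11 and comes back at 12. Luche reduction (NaBH4, CeCl3·7H2O, MeOH, −78 °C) gives (4S,5R)-5-[(tert-butyldimethylsilyl)oxy]-4-[(12Z)-henicos-12-en-1-yl]octa-1,7-diene-3,4-diol F7 as both C3 epimers. This electron-rich terminal diene closes with the less active first-generation Grubbs catalyst RuCl2(=CHPh)(PCy3)2, which barely touches 1,2-disubstituted alkenes, to give (1S,6R)-6-[(tert-butyldimethylsilyl)oxy]-1-[(12Z)-henicos-12-en-1-yl]cyclohex-3-ene-1,2-diol F8 as both C2 epimers. Dess–Martin oxidation of the secondary allylic alcohol gives 12.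

Step 9 (photooxygenation). Possible failures are the ene reaction of singlet oxygen at the chain Z-alkene, α- instead of γ-oxygenation, or incomplete face selectivity. The fallback sets out from 13 and comes back at 16, replacing the cycloaddition by a vinylogous Rubottom oxidation. One equivalent of dimethyldioxirane (acetone/CH2Cl2, −78 °C) epoxidises the electron-rich C3=C4 bond of the silyloxydiene anti to the silyloxy groups, far faster than the isolated Z-alkene, giving 5-[(tert-butyldimethylsilyl)oxy]-4-[(12Z)-henicos-12-en-1-yl]-3,4-bis[(trimethylsilyl)oxy]-7-oxabicyclo[4.1.0]hept-2-ene F9 (epoxide trans to the silyloxy groups, not isolated). F9 opens with silyl transfer to 16, and HF·pyridine then gives 17 as in the main route.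

**Further compounds**
F1 | step 6 | (5R)-5-[(tert-butyldimethylsilyl)oxy]octa-1,7-dien-4-one | C=CCC(=O)[C@H](O[Si](C)(C)C(C)(C)C)CC=C
F2 | step 6 | (6R)-6-[(tert-butyldimethylsilyl)oxy]cyclohex-3-en-1-one | O=C1CC=CC[C@H]1O[Si](C)(C)C(C)(C)C
F3 | step 6 | (6R)-6-[(tert-butyldimethylsilyl)oxy]cyclohex-2-en-1-one | O=C1C=CCC[C@H]1O[Si](C)(C)C(C)(C)C
F4 | step 6 | (1S,6R)-6-[(tert-butyldimethylsilyl)oxy]-1-[(12Z)-henicos-12-en-1-yl]cyclohex-2-en-1-ol | CCCCCCCC/C=C\CCCCCCCCCCC[C@]1(O)C=CCC[C@H]1O[Si](C)(C)C(C)(C)C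
F5 | step 6 | (1S,2S,3R,6S)-3-[(tert-butyldimethylsilyl)oxy]-2-[(12Z)-henicos-12-en-1-yl]-7-oxabicyclo[4.1.0]heptan-2-ol | CCCCCCCC/C=C\CCCCCCCCCCC[C@]1(O)[C@H]2O[C@H]2CC[C@H]1O[Si](C)(C)C(C)(C)C
F6 | step 6 | (1S,2S,6R)-6-[(tert-butyldimethylsilyl)oxy]-1-[(12Z)-henicos-12-en-1-yl]cyclohex-3-ene-1,2-diol | CCCCCCCC/C=C\CCCCCCCCCCC[C@]1(O)[C@@H](O)C=CC[C@H]1O[Si](C)(C)C(C)(C)C
F7 | step 7 | (4S,5R)-5-[(tert-butyldimethylsilyl)oxy]-4-[(12Z)-henicos-12-en-1-yl]octa-1,7-diene-3,4-diol (both C3 epimers) | CCCCCCCC/C=C\CCCCCCCCCCC[C@]([C@H](O[Si](C)(C)C(C)(C)C)CC=C)(O)C(O)C=C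
F8 | step 7 | (1S,6R)-6-[(tert-butyldimethylsilyl)oxy]-1-[(12Z)-henicos-12-en-1-yl]cyclohex-3-ene-1,2-diol (both C2 epimers) | CCCCCCCC/C=C\CCCCCCCCCCC[C@]1(O)C(O)C=CC[C@H]1O[Si](C)(C)C(C)(C)C
F9 | step 9 | 5-[(tert-butyldimethylsilyl)oxy]-4-[(12Z)-henicos-12-en-1-yl]-3,4-bis[(trimethylsilyl)oxy]-7-oxabicyclo[4.1.0]hept-2-ene (epoxide trans to the silyloxy groups) | CCCCCCCC/C=C\CCCCCCCCCCC[C@]1(O[Si](C)(C)C)C(O[Si](C)(C)C)=C[C@@H]2O[C@@H]2[C@H]1O[Si](C)(C)C(C)(C)C
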